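**Retrosynthetic overview**
- Target 29 is traced back to arene 27 by removing the acetyl group at C5' of ring B (Friedel–Crafts acylation) and re-protecting the phenols (three benzyl ethers on ring B, one isopropyl ether on ring A).
- The strategy rests on ring A: C1 (butyryl) sits between the oxygens at C2 and C6, and C4 (OMe) is para to C1 between C3 (Me) and C5 (CH2–ring B). This maps C2–C5 onto a 1,3-dioxygenated 1-silyloxy diene and C1/C6 onto a butyryl alkynyl ether, with disconnection at C1–C2 and C5–C6.
- Diene 24 comes from β-methoxy enoate 12, made from 2,4,6-trihydroxytoluene 1 by formylation, benzylation and two Meldrum's acid homologations; ynone 22 comes from propan-2-ol, trichloroethylene and Weinreb amide 18.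
- Ring order: ring B is bought with 1 and carried through; ring A is built last from open-chain parts in step 10.

Key step: step 10

**Remarks on the chemistry**
- The alkynyl ether oxygen that becomes the C6 hydroxyl is carried as an isopropyl ether. After the cycloaddition the ketone is held by the free C2 hydroxyl, so chelation-assisted BCl3 cleavage of a primary alkyl ether at C6 cannot be relied on. A secondary alkyl ether is cleaved by BCl3 without chelation and should leave the C4 methyl ether alone.
- The target has no stereocentre.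

**Route**

Step 1
Reactants: 1 2,4,6-trihydroxytoluene
Product: 3 2,4,6-trihydroxy-3-methylbenzaldehyde, via iminium chloride 2 (not isolated)
Conditions: POCl3, DMF, EtOAc, 0 °C → rt; then H2O, 60 °C
Reagents that add atoms: N,N-dimethylformamide, CN(C)C=O; water, O
Why: Vilsmeier–Haack formylation, in which the two unsubstituted ring carbons of 1 are equivalent and the iminium group of 2 deactivates the ring against a second attack, so one aldehyde is expected after hydrolysis.

Step 2
Reactants: 3 2,4,6-trihydroxy-3-methylbenzaldehyde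
Product: 4 2,4,6-tris(benzyloxy)-3-methylbenzaldehyde
Conditions: BnBr (3.5 equiv), K2CO3, DMF, 60 °C
Reagents that add atoms: benzyl bromide, BrCc1ccccc1
Why: Williamson ether synthesis, in which the formyl group lowers the carbon nucleophilicity of the phenoxide so that O-alkylation should dominate, and warming with excess bromide should drive the two hydrogen-bonded ortho hydroxyls to completion.

Step 3
Reactants: 4 2,4,6-tris(benzyloxy)-3-methylbenzaldehyde; 5 Meldrum's acid
Product: 8 3-[2,4,6-tris(benzyloxy)-3-methylphenyl]propanoic acid, via arylidene Meldrum's acid 6 (not isolated), via benzyl Meldrum's acid 7 (not isolated)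
Conditions: HCO2H–Et3N (5:2), 95–100 °C; then aq. HCl
Reagents that add atoms: water, O
Why: Knoevenagel condensation followed in the same flask by conjugate hydride transfer from formate to 6 and hydrolysis/decarboxylation of 7, a reduction chosen because benzyl ethers are inert to triethylammonium formate.

Step 4
Reactants: 8 3-[2,4,6-tris(benzyloxy)-3-methylphenyl]propanoic acid; 5 Meldrum's acid
Product: 10 methyl 3-oxo-5-[2,4,6-tris(benzyloxy)-3-methylphenyl]pentanoate, via acyl Meldrum's acid 9 (not isolated)
Conditions: DCC, DMAP, CH2Cl2, 0 °C → rt; then MeOH, reflux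
Reagents that add atoms: methanol, CO
Why: Carbodiimide-mediated C-acylation of Meldrum's acid and methanolysis of 9 with loss of acetone and CO2 is the standard two-carbon homologation of an acid to a β-keto ester.

Step 5
Reactants: 10 methyl 3-oxo-5-[2,4,6-tris(benzyloxy)-3-methylphenyl]pentanoate
Product: 11 methyl 2-methyl-3-oxo-5-[2,4,6-tris(benzyloxy)-3-methylphenyl]pentanoate (racemic)
Conditions: MeI (1.05 equiv), K2CO3, acetone, rt
Reagents that add atoms: iodomethane, CI
Why: Mono-C-alkylation of the β-keto ester enolate with one equivalent of MeI under mild carbonate conditions; the new stereocentre at C2 forms racemic and is erased in step 6.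

Step 6
Reactants: 11 methyl 2-methyl-3-oxo-5-[2,4,6-tris(benzyloxy)-3-methylphenyl]pentanoate
Product: 12 methyl (2E)-3-methoxy-2-methyl-5-[2,4,6-tris(benzyloxy)-3-methylphenyl]pent-2-enoate
Conditions: HC(OMe)3, MeOH, cat. TsOH·H2O, 50 °C; Et3N quench
Reagents that add atoms: trimethyl orthoformate, COC(OC)OC; methanol, CO
Why: Acid-catalysed enol ether formation with the orthoformate as water scavenger is the usual route from β-keto esters to β-methoxy enoates, the conjugated enoate being the thermodynamic product, and any Z or β,γ-unsaturated isomer is tolerated because all converge on one dienolate in step 9.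

Step 7
Reactants: 13 propan-2-ol; 14 trichloroethylene
Product: 17 (E)-1,2-dichloro-1-(propan-2-yloxy)ethene, via potassium propan-2-olate 15 (not isolated), via dichloroethyne 16 (not isolated)
Conditions: KH (2 equiv), THF, 0 °C; then 14, −50 °C → rt
Reagents that add atoms: none
Why: Alkoxide-induced dehydrochlorination of trichloroethylene to 16 and anti addition of 15 to it is the established entry to 1,2-dichlorovinyl ethers of secondary alcohols.

Step 8
Reactants: 17 (E)-1,2-dichloro-1-(propan-2-yloxy)ethene; 18 N-methoxy-N-methylbutanamide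
Product: 22 1-(propan-2-yloxy)hex-1-yn-3-one, via chloro ynol ether 19 (not isolated), via lithium alkoxyacetylide 20 (not isolated), via lithium hemiaminal 21 (not isolated)
Conditions: n-BuLi (2.1 equiv), THF, −78 → −40 °C; 18, −78 → −20 °C; AcOH, THF, −78 °C, then cold pH 7 buffer
Reagents that add atoms: none
Why: Dehydrochlorination by the first equivalent of n-BuLi and chlorine–lithium exchange by the second give acetylide 20, and its Weinreb ketone synthesis stops at chelate 21, so the ynone is released only in the cold acidic quench that also protonates the liberated amine.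

Step 9
Reactants: 12 methyl (2E)-3-methoxy-2-methyl-5-[2,4,6-tris(benzyloxy)-3-methylphenyl]pent-2-enoate
Product: 24 (3Z)-1,3-dimethoxy-2-methyl-5-[2,4,6-tris(benzyloxy)-3-methylphenyl]-1-(trimethylsilyloxy)penta-1,3-diene, via lithium dienolate 23 (not isolated)
Conditions: LiN(iPr)2, THF, −78 °C; Me3SiCl, −78 °C → rt; pentane, filtration under Ar, used crude
Reagents that add atoms: chlorotrimethylsilane, C[Si](C)(C)Cl
Why: γ-Deprotonation of a β-methoxy enoate to the extended dienolate and O-silylation is the standard preparation of 1,3-dialkoxy-1-silyloxy dienes; the C2 methyl group does not compete because its anion would be cross-conjugated, and the arm should settle trans to C2 on the new C3=C4 bond.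

Step 10
Reactants: 24 (3Z)-1,3-dimethoxy-2-methyl-5-[2,4,6-tris(benzyloxy)-3-methylphenyl]-1-(trimethylsilyloxy)penta-1,3-diene; 22 1-(propan-2-yloxy)hex-1-yn-3-one
Product: 27 1-[6-hydroxy-4-methoxy-5-methyl-2-(propan-2-yloxy)-3-[[2,4,6-tris(benzyloxy)-3-methylphenyl]methyl]phenyl]butan-1-one, via cycloadduct 25 (not isolated), via aryl silyl ether 26 (not isolated)
Conditions: 24 (1.5 equiv), toluene, rt → 60 °C; then 1 M HCl, THF, 0 °C
Reagents that add atoms: none
Why: Proposed new method: a β-alkoxy alkynone has not been shown as the two-carbon partner of a fully substituted 1,3-dialkoxy-1-silyloxy diene, the closest known reaction being the Diels–Alder/aromatisation of such dienes with acetylenic ketones and esters. Diene carbon C4, which carries the CH2–ring B arm and the largest HOMO coefficient, should bond to the isopropoxy-bearing β-carbon of 22, the site at which alkoxy ynones accept nucleophiles, while the ketene acetal carbon C1 bonds to the butyryl-bearing carbon, either in one asynchronous (4+2) event or by Mukaiyama–Michael addition followed by attack of the allenolate on the silyloxycarbenium carbon. Either way ring A closes as a six-membered carbocycle through the new C5–C6 and C1–C2 bonds (ring A numbering), giving cyclohexa-1,4-diene 25. 1,4-Elimination of methanol from 25 (ketal OMe and the ring hydrogen at the arm-bearing carbon) gives arene 26 and dilute acid removes the silyl group, so both sp3 centres of 25 vanish and no stereocentre has to be controlled. The only selectivity needed is regiochemical, and it is secured because the donor pattern of the diene and the acceptor pattern of the ynone point the same way; the C2 methyl group of 24 favours the s-cis conformer and the (3Z) geometry keeps the arm on the outside of the diene. The temperature is held at or below 60 °C so that retro-ene loss of propene from the isopropyl ynol ether does not compete.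

Step 11
Reactants: 27 1-[6-hydroxy-4-methoxy-5-methyl-2-(propan-2-yloxy)-3-[[2,4,6-tris(benzyloxy)-3-methylphenyl]methyl]phenyl]butan-1-one
Product: 28 1-[2,6-dihydroxy-4-methoxy-3-methyl-5-[(2,4,6-trihydroxy-3-methylphenyl)methyl]phenyl]butan-1-one
Conditions: BCl3 (excess), C6HMe5 (6 equiv), CH2Cl2, −78 °C → 0 °C; MeOH quench
Reagents that add atoms: none
Why: Lewis acid ether cleavage, in which BCl3 with pentamethylbenzene as cation scavenger removes the three benzyl groups at low temperature and, on warming, the secondary isopropyl group by an SN1-type path that needs no carbonyl chelation, while the C4 methyl ether, which could leave only by SN2 attack, should survive.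

Step 12
Reactants: 28 1-[2,6-dihydroxy-4-methoxy-3-methyl-5-[(2,4,6-trihydroxy-3-methylphenyl)methyl]phenyl]butan-1-one
Product: 29 1-[3-[(3-acetyl-2,4,6-trihydroxy-5-methylphenyl)methyl]-2,6-dihydroxy-4-methoxy-5-methylphenyl]butan-1-one
Conditions: Ac2O (1.2 equiv), BF3·OEt2, 1,4-dioxane, 0 °C → rt; then aq. NaOAc, MeOH, 40 °C
Reagents that add atoms: acetic anhydride, CC(=O)OC(C)=O
Why: Friedel–Crafts C-acylation of a phloroglucinol, directed to C5' of ring B because it is the only unsubstituted aromatic carbon in 28 and lies between two hydroxyls, while ring A is fully substituted and deactivated and the mild basic work-up returns any aryl acetate to the phenol.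

**Compound list**
1 | 2,4,6-trihydroxytoluene | Cc1c(O)cc(O)cc1O | starting material
2 | (2,4,6-trihydroxy-3-methylbenzylidene)dimethyliminium chloride | C[N+](C)=Cc1c(O)c(C)c(O)cc1O.[Cl-] | intermediate (not isolated)
3 | 2,4,6-trihydroxy-3-methylbenzaldehyde | O=Cc1c(O)c(C)c(O)cc1O | intermediate
4 | 2,4,6-tris(benzyloxy)-3-methylbenzaldehyde | O=Cc1c(OCc2ccccc2)c(C)c(OCc2ccccc2)cc1OCc1ccccc1 | intermediate
5 | Meldrum's acid (2,2-dimethyl-1,3-dioxane-4,6-dione) | CC1(C)OC(=O)CC(=O)O1 | starting material
6 | 5-[[2,4,6-tris(benzyloxy)-3-methylphenyl]methylidene]-2,2-dimethyl-1,3-dioxane-4,6-dione | CC1(C)OC(=O)C(=Cc2c(OCc3ccccc3)c(C)c(OCc3ccccc3)cc2OCc2ccccc2)C(=O)O1 | intermediate (not isolated)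
7 | 5-[[2,4,6-tris(benzyloxy)-3-methylphenyl]methyl]-2,2-dimethyl-1,3-dioxane-4,6-dione | CC1(C)OC(=O)C(Cc2c(OCc3ccccc3)c(C)c(OCc3ccccc3)cc2OCc2ccccc2)C(=O)O1 | intermediate (not isolated)
8 | 3-[2,4,6-tris(benzyloxy)-3-methylphenyl]propanoic acid | OC(=O)CCc1c(OCc2ccccc2)c(C)c(OCc2ccccc2)cc1OCc1ccccc1 | intermediate
9 | 5-[1-hydroxy-3-[2,4,6-tris(benzyloxy)-3-methylphenyl]propylidene]-2,2-dimethyl-1,3-dioxane-4,6-dione | CC1(C)OC(=O)C(=C(O)CCc2c(OCc3ccccc3)c(C)c(OCc3ccccc3)cc2OCc2ccccc2)C(=O)O1 | intermediate (not isolated)
10 | methyl 3-oxo-5-[2,4,6-tris(benzyloxy)-3-methylphenyl]pentanoate | COC(=O)CC(=O)CCc1c(OCc2ccccc2)c(C)c(OCc2ccccc2)cc1OCc1ccccc1 | intermediate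
11 | methyl 2-methyl-3-oxo-5-[2,4,6-tris(benzyloxy)-3-methylphenyl]pentanoate (racemic) | COC(=O)C(C)C(=O)CCc1c(OCc2ccccc2)c(C)c(OCc2ccccc2)cc1OCc1ccccc1 | intermediate
12 | methyl (2E)-3-methoxy-2-methyl-5-[2,4,6-tris(benzyloxy)-3-methylphenyl]pent-2-enoate | COC(=O)/C(C)=C(/OC)CCc1c(OCc2ccccc2)c(C)c(OCc2ccccc2)cc1OCc1ccccc1 | intermediate
13 | propan-2-ol | CC(C)O | starting material
14 | trichloroethylene | ClC=C(Cl)Cl | starting material
15 | potassium propan-2-olate | CC(C)[O-].[K+] | intermediate (not isolated)
16 | dichloroethyne | ClC#CCl | intermediate (not isolated)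
17 | (E)-1,2-dichloro-1-(propan-2-yloxy)ethene | CC(C)O/C(Cl)=C\Cl | intermediate
18 | N-methoxy-N-methylbutanamide | CCCC(=O)N(C)OC | starting material
19 | 1-chloro-2-(propan-2-yloxy)ethyne | ClC#COC(C)C | intermediate (not isolated)
20 | lithium (propan-2-yloxy)ethynide | [Li]C#COC(C)C | intermediate (not isolated)
21 | lithium 3-[methoxy(methyl)amino]-1-(propan-2-yloxy)hex-1-yn-3-olate | CCCC(O[Li])(C#COC(C)C)N(C)OC | intermediate (not isolated)
22 | 1-(propan-2-yloxy)hex-1-yn-3-one | CCCC(=O)C#COC(C)C | intermediate
23 | lithium dienolate of 12 | [Li]OC(OC)=C(C)/C(OC)=C/Cc1c(OCc2ccccc2)c(C)c(OCc2ccccc2)cc1OCc1ccccc1 | intermediate (not isolated)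
24 | (3Z)-1,3-dimethoxy-2-methyl-5-[2,4,6-tris(benzyloxy)-3-methylphenyl]-1-(trimethylsilyloxy)penta-1,3-diene | COC(O[Si](C)(C)C)=C(C)/C(OC)=C/Cc1c(OCc2ccccc2)c(C)c(OCc2ccccc2)cc1OCc1ccccc1 | intermediate
25 | 1-[4,6-dimethoxy-5-methyl-2-(propan-2-yloxy)-3-[[2,4,6-tris(benzyloxy)-3-methylphenyl]methyl]-6-(trimethylsilyloxy)cyclohexa-1,4-dien-1-yl]butan-1-one (both sp3 centres unassigned) | CCCC(=O)C1=C(OC(C)C)C(Cc2c(OCc3ccccc3)c(C)c(OCc3ccccc3)cc2OCc2ccccc2)C(OC)=C(C)C1(OC)O[Si](C)(C)C | intermediate (not isolated)
26 | 1-[4-methoxy-5-methyl-2-(propan-2-yloxy)-3-[[2,4,6-tris(benzyloxy)-3-methylphenyl]methyl]-6-(trimethylsilyloxy)phenyl]butan-1-one | CCCC(=O)c1c(O[Si](C)(C)C)c(C)c(OC)c(Cc2c(OCc3ccccc3)c(C)c(OCc3ccccc3)cc2OCc2ccccc2)c1OC(C)C | intermediate (not isolated)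
27 | 1-[6-hydroxy-4-methoxy-5-methyl-2-(propan-2-yloxy)-3-[[2,4,6-tris(benzyloxy)-3-methylphenyl]methyl]phenyl]butan-1-one | CCCC(=O)c1c(O)c(C)c(OC)c(Cc2c(OCc3ccccc3)c(C)c(OCc3ccccc3)cc2OCc2ccccc2)c1OC(C)C | intermediate
28 | 1-[2,6-dihydroxy-4-methoxy-3-methyl-5-[(2,4,6-trihydroxy-3-methylphenyl)methyl]phenyl]butan-1-one | CCCC(=O)c1c(O)c(C)c(OC)c(Cc2c(O)c(C)c(O)cc2O)c1O | intermediate
29 | 1-[3-[(3-acetyl-2,4,6-trihydroxy-5-methylphenyl)methyl]-2,6-dihydroxy-4-methoxy-5-methylphenyl]butan-1-one (CNP0258463.0) | CCCC(=O)c1c(O)c(C)c(OC)c(Cc2c(O)c(C)c(O)c(C(C)=O)c2O)c1O | target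

**Step count**
Total: 12 steps. Longest linear sequence: 10 steps (steps 1–6 and 9–12, from 1); the ynone branch (steps 7–8) joins at step 10.

**Steps most likely to fail**

1. Step 10 (key step). The alkoxy donor may make the ynone too weak an acceptor, so that hydrolysis of the diene or retro-ene breakdown of the ynol ether outruns C–C bond formation, or the first-formed Michael adduct may fail to close. Fallback by known chemistry, setting out from 1 and returning at 29: the bridge is made by joining two finished rings instead of building ring A.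
 - Friedel–Crafts acylation of 1 with butanoyl chloride and AlCl3 should give 1-(2,4,6-trihydroxy-3-methylphenyl)butan-1-one F1.
 - Me2SO4 (1 equiv) and K2CO3 in acetone should methylate only the non-chelated hydroxyl para to the ketone, giving 1-(2,6-dihydroxy-4-methoxy-3-methylphenyl)butan-1-one F2.
 - A Mannich reaction with dimethylmethylideneammonium iodide at the one free ring carbon should give 1-[3-[(dimethylamino)methyl]-2,6-dihydroxy-4-methoxy-5-methylphenyl]butan-1-one F3.
 - Separately, 1 with Ac2O and BF3·OEt2 should give 1-(2,4,6-trihydroxy-3-methylphenyl)ethan-1-one F4.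
 - Heating F3 with F4 in 1,4-dioxane should expel dimethylamine to form an ortho-quinone methide, which the single free ring carbon of F4 traps to give 29.

2. Step 12. Under BF3 the electron-rich ring B may be attacked at the bridge-bearing carbon, with retro-Friedel–Crafts fragmentation of the diarylmethane, or acylation may stop on oxygen. Fallback, setting out from 28 and returning at 29: a Houben–Hoesch reaction with MeCN, ZnCl2 and HCl gas in Et2O at 0 °C should give the ketiminium chloride F5. Its positive charge shuts the ring down against further attack and it cannot form on oxygen. Warm water then hydrolyses F5 to 29.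

3. Step 8. The amine set free from the Weinreb adduct may add to the β-carbon of the ynone, or the ynol ether may be hydrated during the quench. Fallback, setting out from 17 and returning at 22: acetylide 20, generated as in step 8, is added to butanal to give 1-(propan-2-yloxy)hex-1-yn-3-ol F6 (racemic). Oxidation with MnO2 in CH2Cl2 at rt should then give 22 under neutral conditions with no amine present.

**Further compounds**
F1 | step 10 | 1-(2,4,6-trihydroxy-3-methylphenyl)butan-1-one | CCCC(=O)c1c(O)cc(O)c(C)c1O
F2 | step 10 | 1-(2,6-dihydroxy-4-methoxy-3-methylphenyl)butan-1-one | CCCC(=O)c1c(O)cc(OC)c(C)c1O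
F3 | step 10 | 1-[3-[(dimethylamino)methyl]-2,6-dihydroxy-4-methoxy-5-methylphenyl]butan-1-one | CCCC(=O)c1c(O)c(CN(C)C)c(OC)c(C)c1O
F4 | step 10 | 1-(2,4,6-trihydroxy-3-methylphenyl)ethan-1-one | CC(=O)c1c(O)cc(O)c(C)c1O
F5 | step 12 | 1-[3-[[2,6-dihydroxy-4-methoxy-3-methyl-5-butanoylphenyl]methyl]-2,4,6-trihydroxy-5-methylphenyl]ethan-1-iminium chloride | CCCC(=O)c1c(O)c(C)c(OC)c(Cc2c(O)c(C)c(O)c(C(C)=[NH2+])c2O)c1O.[Cl-]
F6 | step 8 | 1-(propan-2-yloxy)hex-1-yn-3-ol (racemic) | CCCC(O)C#COC(C)C
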